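**Assumption:** prostanoid numbering is used (C1 = ester carbon, C9 = ring ketone). The target SMILES decodes to (5S,6R,7R,8R,12S,14Z), with 12‑OH cis to the C8 side chain and the 5,6,7‑triol all‑syn (D‑xylo). Reagents that only add atoms are given by name and SMILES in each step and are not numbered.

## Retrosynthetic overview

1. Punaglandin 2 (19) ⇒ acetylation / acetonide removal ⇒ cyclopentenone 17.
2. 17 ⇒ one operation forming C12–C13 and C8–C12: (Z)‑oct‑2‑enylbarium + (Z)‑γ‑ylidene‑β‑chlorobutenolide 14 (lactone 1,2‑addition, ring opening, chelation‑controlled intramolecular aldol). C8 and C12 are set from C7; the conventional C7–C8 aldol is not used.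
3. 14 ⇒ vinylogous Mukaiyama aldol/elimination (C8–C9) of 4‑chlorofuran‑2(5H)‑one (from tetronic acid) with aldehyde 10.
4. 10 ⇒ D‑xylose (C4–C8; xylose C2–C4 become C5–C7) + a three‑carbon Wittig reagent (C1–C3).
5. Ring order: dioxolanes (protection) → butenolide (carried from tetronic acid) → cyclopentenone formed last by recyclisation of the butenolide.

## Route

**Step 1**
Reactants: 1, D‑xylose
Product: 2, D‑xylose diethyl dithioacetal
Conditions: EtSH, conc. HCl, 0 °C
Reagents that add atoms: ethanethiol, CCS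
Why: Fischer dithioacetalisation traps the open‑chain aldehyde; no stereocentre is touched.

**Step 2**
Reactants: 2
Product: 3, 2,3:4,5‑di‑O‑isopropylidene‑D‑xylose diethyl dithioacetal
Conditions: Me2C(OMe)2, acetone, TsOH (cat.), rt
Reagents that add atoms: 2,2‑dimethoxypropane, COC(C)(C)OC
Why: Thermodynamic acetonation gives the trans‑dioxolane on the threo 2,3‑diol plus the terminal 4,5‑dioxolane.

**Step 3**
Reactants: 3
Product: 4, 2,3:4,5‑di‑O‑isopropylidene‑aldehydo‑D‑xylose
Conditions: I2, NaHCO3, acetone/H2O, 0 °C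
Reagents that add atoms: water, O
Why: Mild oxidative dethioacetalisation; buffered conditions keep both acetonides and the α‑stereocentre intact.

**Step 4**
Reactants: 4; 5, (2‑carboxyethyl)triphenylphosphonium bromide
Product: 6, methyl (3Z)‑2,3,4‑trideoxy‑5,6:7,8‑di‑O‑isopropylidene‑D‑xylo‑oct‑3‑enonate
Conditions: 5, NaHMDS (2 equiv), THF, −78 → 0 °C; 4, −78 °C → rt; then MeI, DMF, rt
Reagents that add atoms: iodomethane, CI
Why: Wittig olefination with the carboxylate ylide installs C1–C3, and the carboxylate is O‑methylated in the same pot; alkene geometry is irrelevant because it is hydrogenated next.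

**Step 5**
Reactants: 6
Product: 7, methyl 2,3,4‑trideoxy‑5,6:7,8‑di‑O‑isopropylidene‑D‑xylo‑octonate
Conditions: H2 (1 atm), Pd/C, EtOAc, rt
Reagents that add atoms: none
Why: Heterogeneous hydrogenation of the only alkene; acetonides and ester are inert.

**Step 6**
Reactants: 7
Product: 8, methyl 2,3,4‑trideoxy‑5,6‑O‑isopropylidene‑D‑xylo‑octonate (7,8‑diol)
Conditions: AcOH/H2O (3:2), rt
Reagents that add atoms: none
Why: Selective hydrolysis of the less substituted terminal acetonide; the internal trans‑dioxolane hydrolyses much more slowly.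

**Step 7**
Reactants: 8
Product: 9, the 7,8‑bis‑O‑triethylsilyl ether of 8
Conditions: TESCl, imidazole, DMF, 0 °C → rt
Reagents that add atoms: chlorotriethylsilane, CC[Si](Cl)(CC)CC
Why: Exhaustive silylation of the diol.

**Step 8**
Reactants: 9
Product: 10, methyl 5,6‑O‑isopropylidene‑8‑oxo‑7‑O‑triethylsilyl‑D‑xylo‑5,6,7‑trihydroxyoctanoate (C8 aldehyde)
Conditions: (COCl)2, DMSO, CH2Cl2, −78 → −30 °C; Et3N, −78 → 0 °C
Reagents that add atoms: none
Why: Swern conditions oxidatively cleave a primary TES ether directly to the aldehyde while the secondary TES ether survives; low temperature limits epimerisation at C7.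

**Step 9**
Reactants: 11, tetronic acid
Product: 12, 4‑chlorofuran‑2(5H)‑one
Conditions: (COCl)2, DMF (cat.), CH2Cl2, 0 °C → rt
Reagents that add atoms: oxalyl chloride, ClC(=O)C(=O)Cl
Why: Vilsmeier‑type conversion of the vinylogous acid into the vinylogous acid chloride; this chlorine becomes C10–Cl.

**Step 10**
Reactants: 10; 12
Product: 13, methyl 8‑[(2Z)‑3‑chloro‑5‑oxofuran‑2(5H)‑ylidene]‑5,6‑O‑isopropylidene‑7‑O‑triethylsilyl‑D‑xylo‑5,6,7‑trihydroxyoctanoate
Conditions: 12, TBSOTf, i‑Pr2NEt, CH2Cl2, 0 °C; then 10, −78 → −20 °C; then DBU, −20 → 0 °C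
Reagents that add atoms: none
Why: In situ 2‑silyloxyfuran formation, vinylogous Mukaiyama aldol at the furanone γ‑carbon (C8–C9 bond) and E1cB loss of silanol; the Z‑ylidene is favoured because the E isomer clashes with the ring chlorine, and C7 is not involved.

**Step 11**
Reactants: 13
Product: 14, the 7‑hydroxy (Z)‑ylidenebutenolide (13 without TES)
Conditions: HF·pyridine, pyridine, THF, 0 °C
Reagents that add atoms: none
Why: Buffered fluoride desilylation; acetonide, ester and the base‑sensitive ylidenebutenolide are untouched.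

**Step 12**
Reactants: 15, (Z)‑oct‑2‑en‑1‑ol
Product: 16, (Z)‑1‑chlorooct‑2‑ene
Conditions: NCS, Me2S, CH2Cl2, −20 → 0 °C
Reagents that add atoms: N‑chlorosuccinimide, ClN1C(=O)CCC1=O
Why: Corey–Kim allylic chlorination proceeds without allylic transposition or Z/E isomerisation.

**Step 13 (key step)**
Reactants: 14; 16
Product: 17, methyl (8R,12S,14Z)‑10‑chloro‑7,12‑dihydroxy‑5,6‑O‑isopropylidene‑9‑oxoprosta‑10,14‑dienoate (C5–C7 D‑xylo, as in the target)
Conditions: Ba* (BaI2, Li biphenylide, THF, rt); 16 (2.1 equiv), −78 °C; cannulate into 14, THF, −78 → −45 °C; AcOH quench at −78 °C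
Reagents that add atoms: none (16 supplies the octenyl group)
Why: Proposed new method: the first equivalent of the α‑selective, geometry‑retaining (Z)‑allylbarium deprotonates C7–OH and the second adds 1,2 to the enol‑lactone carbonyl (much more electrophilic than the methyl ester); the tetrahedral intermediate expels the enolate oxygen to give a Z‑enedione whose C8=C9 enolate keeps the ylidene geometry (O9 cis to C7), so Ba2+ bridges O7 and O9 in a Fráter–Seebach‑type six‑membered chelate and also binds the new C12 ketone; the 5‑(enolendo) aldol (equivalently a conrotatory 4π closure with C7 and C13 "out") then occurs on the enolate face anti to the C6 branch, giving 8R (7,8‑anti) and placing the C12 oxygen cis to the C7 chain (12S, octenyl trans to the α‑chain, also the thermodynamic arrangement); the closest known reactions are the hydride‑ or alkyllithium‑triggered rearrangement of 4‑ylidenebutenolides to 4‑hydroxycyclopent‑2‑enones, chelation‑controlled reactions of β‑alkoxide enolates, and allylbarium carbonyl additions.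

**Step 14**
Reactants: 17
Product: 18, methyl (5S,6R,7R,8R,12S,14Z)‑10‑chloro‑5,6,7,12‑tetrahydroxy‑9‑oxoprosta‑10,14‑dienoate
Conditions: CSA (cat.), MeOH, 0 °C → rt; used crude
Reagents that add atoms: none
Why: Acid‑catalysed transacetalisation removes the acetonide; methanol solvent suppresses δ‑lactonisation of 5‑OH onto the ester, and the tertiary allylic alcohol next to the electron‑poor chloroenone does not ionise.

**Step 15**
Reactants: 18
Product: 19, punaglandin 2
Conditions: Ac2O, pyridine, CH2Cl2, 0 °C → rt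
Reagents that add atoms: acetic anhydride, CC(=O)OC(C)=O
Why: The three secondary hydroxyls are acetylated while the hindered tertiary 12‑OH is not; the weak base at low temperature avoids β‑elimination of the 7‑acetate.

## Compound list

1 | D‑xylose (open‑chain form) | O=C[C@H](O)[C@@H](O)[C@H](O)CO | starting material
2 | D‑xylose diethyl dithioacetal | CCSC(SCC)[C@H](O)[C@@H](O)[C@H](O)CO | intermediate
3 | 2,3:4,5‑di‑O‑isopropylidene‑D‑xylose diethyl dithioacetal | CCSC(SCC)[C@H](O1)[C@@H](OC1(C)C)[C@H]2COC(C)(C)O2 | intermediate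
4 | 2,3:4,5‑di‑O‑isopropylidene‑aldehydo‑D‑xylose | O=C[C@H](O1)[C@@H](OC1(C)C)[C@H]2COC(C)(C)O2 | intermediate
5 | (2‑carboxyethyl)triphenylphosphonium bromide | OC(=O)CC[P+](c1ccccc1)(c1ccccc1)c1ccccc1.[Br-] | starting material
6 | methyl (3Z)‑2,3,4‑trideoxy‑5,6:7,8‑di‑O‑isopropylidene‑D‑xylo‑oct‑3‑enonate | COC(=O)C/C=C\[C@H](O1)[C@@H](OC1(C)C)[C@H]2COC(C)(C)O2 | intermediate
7 | methyl 2,3,4‑trideoxy‑5,6:7,8‑di‑O‑isopropylidene‑D‑xylo‑octonate | COC(=O)CCC[C@H](O1)[C@@H](OC1(C)C)[C@H]2COC(C)(C)O2 | intermediate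
8 | methyl 2,3,4‑trideoxy‑5,6‑O‑isopropylidene‑D‑xylo‑octonate | COC(=O)CCC[C@H](O1)[C@@H](OC1(C)C)[C@H](O)CO | intermediate
9 | 7,8‑bis‑O‑triethylsilyl ether of 8 | COC(=O)CCC[C@H](O1)[C@@H](OC1(C)C)[C@H](O[Si](CC)(CC)CC)CO[Si](CC)(CC)CC | intermediate
10 | methyl 5,6‑O‑isopropylidene‑8‑oxo‑7‑O‑triethylsilyl‑D‑xylo‑5,6,7‑trihydroxyoctanoate | COC(=O)CCC[C@H](O1)[C@@H](OC1(C)C)[C@H](O[Si](CC)(CC)CC)C=O | intermediate
11 | tetronic acid | OC1=CC(=O)OC1 | starting material
12 | 4‑chlorofuran‑2(5H)‑one | ClC1=CC(=O)OC1 | intermediate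
13 | (Z)‑ylidenebutenolide, 7‑OTES | COC(=O)CCC[C@H](O1)[C@@H](OC1(C)C)[C@H](O[Si](CC)(CC)CC)/C=C2\OC(=O)C=C2Cl | intermediate
14 | (Z)‑ylidenebutenolide, 7‑OH | COC(=O)CCC[C@H](O1)[C@@H](OC1(C)C)[C@H](O)/C=C2\OC(=O)C=C2Cl | intermediate
15 | (Z)‑oct‑2‑en‑1‑ol | CCCCC/C=C\CO | starting material
16 | (Z)‑1‑chlorooct‑2‑ene | CCCCC/C=C\CCl | intermediate
17 | methyl (8R,12S,14Z)‑10‑chloro‑7,12‑dihydroxy‑5,6‑O‑isopropylidene‑9‑oxoprosta‑10,14‑dienoate | COC(=O)CCC[C@H](O1)[C@@H](OC1(C)C)[C@H](O)[C@H]2C(=O)C(Cl)=C[C@]2(O)C/C=C\CCCCC | intermediate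
18 | methyl (5S,6R,7R,8R,12S,14Z)‑10‑chloro‑5,6,7,12‑tetrahydroxy‑9‑oxoprosta‑10,14‑dienoate | COC(=O)CCC[C@H](O)[C@@H](O)[C@H](O)[C@H]1C(=O)C(Cl)=C[C@]1(O)C/C=C\CCCCC | intermediate
19 | punaglandin 2, methyl (5S,6R,7R,8R,12S,14Z)‑5,6,7‑triacetoxy‑10‑chloro‑12‑hydroxy‑9‑oxoprosta‑10,14‑dienoate | CCCCC/C=C\C[C@@]1(O)C=C(Cl)C(=O)[C@@H]1[C@@H](OC(C)=O)[C@H](OC(C)=O)[C@H](CCCC(=O)OC)OC(C)=O | target

## Totals and risks

Total steps: 15. Longest linear sequence: 13 (steps 1–8, 10, 11, 13, 14, 15); steps 9 and 12 are one‑step side branches.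

Stereochemistry: C5, C6, C7 come from D‑xylose C2, C3, C4; C8 and C12 are both set in step 13; the 14Z alkene comes from 15.

Three steps most likely to fail:

1. **Step 13 (allylbarium addition / ring opening / chelation‑controlled aldol).** Risks are attack on the methyl ester or substitution at C10–Cl, over‑addition to the new ketone, enolate equilibration to C13, and modest or wrong facial selectivity. Fallback: abandon the cascade and revert to the classical convergent aldol. Make 2‑chloro‑4‑hydroxy‑4‑[(Z)‑oct‑2‑enyl]cyclopent‑2‑enone separately (same alkylative rearrangement on 4‑chloro‑5‑methylenefuran‑2(5H)‑one, then resolution), silylate the tertiary OH, and couple its lithium enolate with the C1–C7 aldehyde obtained by NaIO4 cleavage of diol 8.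

2. **Step 10 (vinylogous aldol / DBU elimination).** Risks are epimerisation at C7 (via the aldehyde or by vinylogous deprotonation of the product), β‑elimination of the C6 oxygen, and E/Z mixtures. Fallback: build the ylidenebutenolide without an aldol. Homologate 10 to the terminal alkyne (Ohira–Bestmann) and use Pd/Cu Sonogashira coupling with 5‑exo‑dig lactonisation onto (Z)‑3‑iodoacrylic acid to give the des‑chloro Z‑ylidenebutenolide. Chlorine is then introduced at C10 after the cascade by enone epoxidation and HCl opening/dehydration.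

3. **Step 14, with step 15 (acetonide removal and triacetylation).** Risks are δ‑lactonisation of 5‑OH onto the C1 ester, acetonide migration to O6/O7 or O7/O12, dehydration of the β‑hydroxy ketone, and β‑elimination of the 7‑acetate to the punaglandin‑4‑type dienone. Fallback: change the C1 strategy. Carry C1 as CH2OTBDPS (Wittig in step 4 with a 3‑silyloxypropyl ylide) so no ester is present in steps 13–15; after triacetylation, remove the silyl group (HF·pyridine), oxidise to the acid (TEMPO/PhI(OAc)2) and methylate (TMSCHN2).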